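The synthesis rests on cutting the C3'–C8'' biaryl bond (C3' in ring B of genistein unit 1, C8'' in ring A of unit 2). The carbons next to this bond carry O4' (ring B) and O7'' plus the ring oxygen O1'' (ring A). A one-carbon link from O4' to the lone hydroxyl of symmetric 3,5-dimethoxyphenol can therefore steer a palladium-catalysed C–H arylation. In one operation the key step forms the biaryl bond, closes a sacrificial dibenzo-1,3-dioxepine and marks the bridged oxygen as the later O1''. Its precursor 6 is the mixed diaryl formaldehyde acetal of methyl (3-bromo-4-hydroxyphenyl)acetate and 3,5-dimethoxyphenol. Both pyranones follow, and resolution delivers the (M) axis.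

Key step: step 4

Assumption: the SMILES string cannot encode the biaryl axis, so 15 and 16 share one string, and the axis of the free hexaphenol is taken to be configurationally stable at room temperature, as its (M) descriptor implies.

Design notes:
- (a) The chloromethyl ether is raised on the bromoarene, not on the trioxygenated ring. SO2Cl2 and MeSCl would attack the latter.
- (b) The methyl ester is kept until ring A of unit 2 has been acylated, so the molecule never holds a free arylacetic acid and an unacylated dimethoxyphenol ring together.
- (c) The bridge carbon is removed as a dithiane, so no one-carbon electrophile is left beside the electron-rich ring.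

Step 1
Reactants: 1 methyl 2-(3-bromo-4-hydroxyphenyl)acetate; 2 chloromethyl methyl sulfide
Product: 3 methyl 2-[3-bromo-4-(methylsulfanylmethoxy)phenyl]acetate
Conditions: K2CO3, NaI (cat.), DMF, rt
Reagents that add atoms: none
Why: Williamson-type O-alkylation of the acidic ortho-bromophenol by the activated α-chloro sulfide should proceed under carbonate conditions that are too weak to enolise the arylacetate.

Step 2
Reactants: 3 methyl 2-[3-bromo-4-(methylsulfanylmethoxy)phenyl]acetate
Product: 4 methyl 2-[3-bromo-4-(chloromethoxy)phenyl]acetate
Conditions: SO2Cl2, CH2Cl2, 0 °C; volatiles off in vacuo, crude 4 used at once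
Reagents that add atoms: sulfuryl chloride, O=S(=O)(Cl)Cl
Why: Chlorinolysis of an O,S-acetal (S-chlorination, then collapse to the α-chloro ether and MeSCl) is a known entry to aryl chloromethyl ethers, and it is run on the brominated, mono-oxygenated ring because that ring resists ring chlorination and sulfenylation.

Step 3
Reactants: 4 methyl 2-[3-bromo-4-(chloromethoxy)phenyl]acetate; 5 3,5-dimethoxyphenol
Product: 6 methyl 2-[3-bromo-4-[(3,5-dimethoxyphenoxy)methoxy]phenyl]acetate
Conditions: Cs2CO3, DMF, 0 °C to rt
Reagents that add atoms: none
Why: In this Williamson etherification the hard chloromethyl ether should be taken by the phenoxide oxygen of 5 in a dipolar aprotic solvent, which gives the unsymmetrical diaryl formaldehyde acetal without a statistical mixture.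

Step 4
Reactants: 6 methyl 2-[3-bromo-4-[(3,5-dimethoxyphenoxy)methoxy]phenyl]acetate
Product: 7 methyl 2-(1,3-dimethoxydibenzo[d,f][1,3]dioxepin-10-yl)acetate
Conditions: Pd(OAc)2 (10 mol%), PCy3·HBF4 (20 mol%), PivOH (30 mol%), K2CO3, DMA (0.05 M), 120 °C, Ar
Reagents that add atoms: none
Why: Zerovalent palladium formed in situ from Pd(OAc)2 and PCy3 inserts into the C3'–Br bond of 6, bromide is exchanged for pivalate, and the carboxylate takes the proton of the phenoxy C–H next to the bridging oxygen while palladium binds that carbon (concerted metalation–deprotonation). The closest known reaction type is the carboxylate-assisted intramolecular direct arylation of tethered aryl bromides, established for five-, six- and seven-membered closures, so only the O–CH2–O tether is a new substrate feature. The seven-membered 1,3-dioxepine ring closes by C–C reductive elimination from an eight-membered diarylpalladacycle made up of Pd, C3', C4', O4', CH2, O1'', C8a'' and C8''. No stereocentre is created and the CH2-bridged axis should invert readily at the reaction temperature, so 7 carries no fixed configuration. The step needs site selectivity on the phenoxy ring, and the substrate secures it because the three-atom tether lets palladium reach only the two carbons ortho to the bridging oxygen, which are equivalent by symmetry, while the C–H between the two methoxy groups is out of reach. Chemoselectivity against enolate arylation and ester loss is secured by the weak, anhydrous base K2CO3 and by dilution, which favours the intramolecular pathway.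

Step 5
Reactants: 7 methyl 2-(1,3-dimethoxydibenzo[d,f][1,3]dioxepin-10-yl)acetate
Product: 8 methyl 2-[4-hydroxy-3-(2-hydroxy-4,6-dimethoxyphenyl)phenyl]acetate
Conditions: HS(CH2)3SH, BF3·OEt2, CH2Cl2, 0 °C to rt
Reagents that add atoms: none
Why: In this Lewis-acid-promoted transthioacetalisation BF3 opens the diaryl acetal to an aryloxycarbenium ion that the soft dithiol should intercept faster than any arene, so the bridge carbon is locked away as 1,3-dithiane while the aryl methyl ethers and the methyl ester stay inert at this temperature.

Step 6
Reactants: 8 methyl 2-[4-hydroxy-3-(2-hydroxy-4,6-dimethoxyphenyl)phenyl]acetate; 9 4-methoxyphenylacetic acid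
Product: 10 methyl 2-[4-hydroxy-3-[2-hydroxy-4,6-dimethoxy-3-[2-(4-methoxyphenyl)acetyl]phenyl]phenyl]acetate
Conditions: BF3·OEt2 (solvent), 70 °C, Ar; ice-water work-up
Reagents that add atoms: none
Why: Friedel–Crafts acylation in BF3·OEt2 with Fries-type equilibration should place the acyl group ortho to the only free hydroxyl of the dimethoxyphenol ring, where the ketone is held as a six-membered BF2 chelate, whereas ring B is far less activated and the methyl ester is no acyl donor here and so keeps the molecule from acylating itself.

Step 7
Reactants: 10 methyl 2-[4-hydroxy-3-[2-hydroxy-4,6-dimethoxy-3-[2-(4-methoxyphenyl)acetyl]phenyl]phenyl]acetate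
Product: 11 2-[4-hydroxy-3-[2-hydroxy-4,6-dimethoxy-3-[2-(4-methoxyphenyl)acetyl]phenyl]phenyl]acetic acid
Conditions: LiOH, THF–MeOH–H2O (degassed), rt; then 1 M HCl
Reagents that add atoms: lithium hydroxide (supplies the carboxyl OH oxygen), [Li+].[OH-]
Why: Saponification is placed at the deoxybenzoin stage, where no base-sensitive pyranone exists yet and where the acylated ring A of unit 2 is too deactivated to be attacked by the acid that is unveiled.

Step 8
Reactants: 11 2-[4-hydroxy-3-[2-hydroxy-4,6-dimethoxy-3-[2-(4-methoxyphenyl)acetyl]phenyl]phenyl]acetic acid; 12 phloroglucinol (anhydrous)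
Product: 14 racemic 5,7-dihydroxy-3-[4-hydroxy-3-[5,7-dimethoxy-3-(4-methoxyphenyl)-4-oxochromen-8-yl]phenyl]chromen-4-one, via bis-deoxybenzoin 13 (not isolated)
Conditions: BF3·OEt2 (solvent), 80 °C; cool, DMF, then MeSO2Cl, 50 to 80 °C; ice-water work-up
Reagents that add atoms: N,N-dimethylformamide (one CH carbon for each pyranone, C2 and C2''), CN(C)C=O
Why: In this one-pot isoflavone synthesis Friedel–Crafts acylation of symmetric phloroglucinol (one possible regioisomer) gives 13, the Vilsmeier-type iminium salt from DMF and MeSO2Cl then formylates both activated methylene groups, and each ortho hydroxyl closes onto the new carbon with loss of dimethylamine, unit 2 having only O1'' available so that only the 8-aryl chromone can form.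

Step 9
Reactants: 14 racemic 5,7-dihydroxy-3-[4-hydroxy-3-[5,7-dimethoxy-3-(4-methoxyphenyl)-4-oxochromen-8-yl]phenyl]chromen-4-one
Product: 15 racemic bisoflavolin D
Conditions: BBr3 (excess), CH2Cl2, −78 °C to rt; then H2O
Reagents that add atoms: none
Why: In this Lewis-acid ether cleavage BBr3 binds each methoxy oxygen and bromide removes the methyl group by SN2, a standard global demethylation of methylated biflavonoids that should leave the chromone rings and the biaryl bond untouched at or below room temperature.

Step 10
Reactants: 15 racemic bisoflavolin D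
Product: 16 (M)-bisoflavolin D
Conditions: semi-preparative HPLC, immobilised amylose tris(3,5-dimethylphenylcarbamate) phase, n-hexane–EtOH–0.1% TFA, 20 °C; (M) fraction assigned by ECD
Reagents that add atoms: none
Why: In this chromatographic resolution the C3'–C8'' axis is set by physical separation of the two atropisomers and not by induction, it comes last so that no hot or acidic step can scramble it, and the (M) fraction is to be identified by comparing its ECD curve with a computed one.

Compound list
1 | methyl 2-(3-bromo-4-hydroxyphenyl)acetate | COC(=O)Cc1ccc(O)c(Br)c1 | starting material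
2 | chloromethyl methyl sulfide | CSCCl | starting material
3 | methyl 2-[3-bromo-4-(methylsulfanylmethoxy)phenyl]acetate | COC(=O)Cc1ccc(OCSC)c(Br)c1 | intermediate
4 | methyl 2-[3-bromo-4-(chloromethoxy)phenyl]acetate | COC(=O)Cc1ccc(OCCl)c(Br)c1 | intermediate
5 | 3,5-dimethoxyphenol | COc1cc(O)cc(OC)c1 | starting material
6 | methyl 2-[3-bromo-4-[(3,5-dimethoxyphenoxy)methoxy]phenyl]acetate | COC(=O)Cc1ccc(OCOc2cc(OC)cc(OC)c2)c(Br)c1 | intermediate
7 | methyl 2-(1,3-dimethoxydibenzo[d,f][1,3]dioxepin-10-yl)acetate (bridged axis not fixed) | COC(=O)Cc1ccc2OCOc3cc(OC)cc(OC)c3-c2c1 | intermediate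
8 | methyl 2-[4-hydroxy-3-(2-hydroxy-4,6-dimethoxyphenyl)phenyl]acetate (racemic axis) | COC(=O)Cc1ccc(O)c(-c2c(O)cc(OC)cc2OC)c1 | intermediate
9 | 4-methoxyphenylacetic acid | COc1ccc(CC(=O)O)cc1 | starting material
10 | methyl 2-[4-hydroxy-3-[2-hydroxy-4,6-dimethoxy-3-[2-(4-methoxyphenyl)acetyl]phenyl]phenyl]acetate (racemic axis) | COC(=O)Cc1ccc(O)c(-c2c(O)c(C(=O)Cc3ccc(OC)cc3)c(OC)cc2OC)c1 | intermediate
11 | 2-[4-hydroxy-3-[2-hydroxy-4,6-dimethoxy-3-[2-(4-methoxyphenyl)acetyl]phenyl]phenyl]acetic acid (racemic axis) | OC(=O)Cc1ccc(O)c(-c2c(O)c(C(=O)Cc3ccc(OC)cc3)c(OC)cc2OC)c1 | intermediate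
12 | phloroglucinol | Oc1cc(O)cc(O)c1 | starting material
13 | 2-[4-hydroxy-3-[2-hydroxy-4,6-dimethoxy-3-[2-(4-methoxyphenyl)acetyl]phenyl]phenyl]-1-(2,4,6-trihydroxyphenyl)ethanone (bis-deoxybenzoin, racemic axis, not isolated) | O=C(Cc1ccc(O)c(-c2c(O)c(C(=O)Cc3ccc(OC)cc3)c(OC)cc2OC)c1)c1c(O)cc(O)cc1O | intermediate
14 | 5,7-dihydroxy-3-[4-hydroxy-3-[5,7-dimethoxy-3-(4-methoxyphenyl)-4-oxochromen-8-yl]phenyl]chromen-4-one (racemic axis) | O=c1c(-c2ccc(O)c(-c3c(OC)cc(OC)c4c(=O)c(-c5ccc(OC)cc5)coc34)c2)coc2cc(O)cc(O)c12 | intermediate
15 | racemic bisoflavolin D, 3-[3-[5,7-dihydroxy-3-(4-hydroxyphenyl)-4-oxochromen-8-yl]-4-hydroxyphenyl]-5,7-dihydroxychromen-4-one | O=c1c(-c2ccc(O)c(-c3c(O)cc(O)c4c(=O)c(-c5ccc(O)cc5)coc34)c2)coc2cc(O)cc(O)c12 | intermediate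
16 | (M)-bisoflavolin D, (M) configuration at the C3'–C8'' axis | O=c1c(-c2ccc(O)c(-c3c(O)cc(O)c4c(=O)c(-c5ccc(O)cc5)coc34)c2)coc2cc(O)cc(O)c12 | target

Total step count: 10. Longest linear sequence: 10 steps (1 to 16). Compounds 2, 5, 9 and 12 enter as purchased.

Steps most likely to fail

1. Step 4 (direct arylation).
- Risk: metalation of the crowded C–H between two oxygen substituents may be slower than hydrodebromination or intermolecular coupling, and closure of the seven-membered ring may stall.
- Fallback: C–H activation is replaced by a reductive coupling of two carbon–halogen bonds across the same tether. It sets out from 5 and 4 and comes back at 7. Iodination of 5 ortho to the hydroxyl (I2, NaHCO3, THF–H2O, 0 °C, para isomer removed by chromatography) would give 2-iodo-3,5-dimethoxyphenol F1. Alkylation of F1 with 4 under the conditions of step 3 would give methyl 2-[3-bromo-4-[(2-iodo-3,5-dimethoxyphenoxy)methoxy]phenyl]acetate F2. An intramolecular Ullmann-type reductive coupling with zerovalent nickel made in situ (NiBr2(PPh3)2 cat., Zn, Et4NI, THF, 50 °C) would then join the two halogen-bearing carbons to give 7.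

2. Step 5 (opening of the acetal).
- Risk: the diaryl acetal may open sluggishly, the released one-carbon electrophile may be captured by the electron-rich ring in a Friedel–Crafts sense, and long exposure may start ether cleavage.
- Fallback: Lewis-acid solvolysis is replaced by a silylative, iodide-driven dealkylation. Both phenols then emerge masked and the bridge carbon leaves as an inert dihalide. It sets out from 7 and comes back at 8. Me3SiI (a little over 2 equiv, CH2Cl2, 0 °C, short contact so that methyl ethers and the methyl ester are not reached) would give methyl 2-[3-(2,4-dimethoxy-6-trimethylsilyloxyphenyl)-4-trimethylsilyloxyphenyl]acetate F3. Brief methanolysis of F3 at room temperature would give 8.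

3. Step 6 (first acylation).
- Risk: acylation may occur para to the hydroxyl between the methoxy groups. The water released may partly hydrolyse the methyl ester, which would allow self-acylation. Acid may also induce ring closure of O4' onto the dimethoxyphenol ring before that ring is deactivated.
- Fallback: direct C-acylation is replaced by a water-free O-acylation and acyl migration. It sets out from 8 and comes back at 11. Commercial 4-methoxyphenylacetyl chloride (Et3N, DMAP cat., CH2Cl2, 0 °C) would esterify both phenols to methyl 2-[4-[2-(4-methoxyphenyl)acetoxy]-3-[2-[2-(4-methoxyphenyl)acetoxy]-4,6-dimethoxyphenyl]phenyl]acetate F4. A Fries rearrangement (BF3·OEt2, 60 °C) would move the acyl group from O1'' to the adjacent ring carbon and leave the ester on the unactivated ring B in place. This would give methyl 2-[3-[2-hydroxy-4,6-dimethoxy-3-[2-(4-methoxyphenyl)acetyl]phenyl]-4-[2-(4-methoxyphenyl)acetoxy]phenyl]acetate F5. LiOH under the conditions of step 7 would cleave the aryl ester and the methyl ester of F5 together to give 11.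

Further compounds
F1 | step 4 | 2-iodo-3,5-dimethoxyphenol | COc1cc(O)c(I)c(OC)c1
F2 | step 4 | methyl 2-[3-bromo-4-[(2-iodo-3,5-dimethoxyphenoxy)methoxy]phenyl]acetate | COC(=O)Cc1ccc(OCOc2cc(OC)cc(OC)c2I)c(Br)c1
F3 | step 5 | methyl 2-[3-(2,4-dimethoxy-6-trimethylsilyloxyphenyl)-4-trimethylsilyloxyphenyl]acetate | COC(=O)Cc1ccc(O[Si](C)(C)C)c(-c2c(O[Si](C)(C)C)cc(OC)cc2OC)c1
F4 | step 6 | methyl 2-[4-[2-(4-methoxyphenyl)acetoxy]-3-[2-[2-(4-methoxyphenyl)acetoxy]-4,6-dimethoxyphenyl]phenyl]acetate | COC(=O)Cc1ccc(OC(=O)Cc2ccc(OC)cc2)c(-c2c(OC(=O)Cc3ccc(OC)cc3)cc(OC)cc2OC)c1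
F5 | step 6 | methyl 2-[3-[2-hydroxy-4,6-dimethoxy-3-[2-(4-methoxyphenyl)acetyl]phenyl]-4-[2-(4-methoxyphenyl)acetoxy]phenyl]acetate | COC(=O)Cc1ccc(OC(=O)Cc2ccc(OC)cc2)c(-c2c(O)c(C(=O)Cc3ccc(OC)cc3)c(OC)cc2OC)c1
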